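Start from the early minutes of the ochre run: the readings up to 1.50 min show solid substrate leaving at 0.115 min⁻¹ of its charge, while [starting material] averages about 4.45 %. From 2.50 min to 5.00 min it leaves at 0.0884 min⁻¹, with [starting material] level near 13.1 %.

- ochre: solid substrate 0.50 M; coupling partner 3 equiv; free catalyst 0.15 mol%; run made earlier
- flask: solid substrate 0.50 M; coupling partner 3.00 equiv; free catalyst 0.1 mol%; time 15 min

ochre run (percent of the solid substrate charged)

| time / min | solid substrate / % | product / % | starting material / % |
|---|---|---|---|
| 0.333 | 95.7 | 1.3 | 2.6 |
| 0.833 | 91.8 | 2.5 | 6.0 |
| 1.50 | 82.8 | 8.7 | 8.9 |
| 2.50 | 74.1 | 14.1 | 13.1 |
| 3.00 | 69.8 | 19.0 | 13.7 |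
| 5.00 | 52.0 | 33.4 | 12.6 |

(each reading ± 1 percentage point)

- product is meant together with its crystals
- solid, in amounts per volume of the solution: crystals, solid substrate
- reactions considered so far: solid substrate <-> starting material; catalyst intermediate C -> free catalyst + product; coupling partner + free catalyst <-> catalyst intermediate A; catalyst intermediate B -> by-product + catalyst intermediate C; starting material + catalyst intermediate A <-> catalyst intermediate B; crystals <-> product
- at the start none of the solid substrate is in solution
- what has only dissolved of solid substrate counts as not reacted
- the reaction counts as stopped when no species that holds the solid substrate changes by six tenths of a point or more over the second half of the time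
- starting material means what is dissolved; the solid is not counted in it
- no earlier run changes the charge of free catalyst; that part of a forecast is a guess

- the state of affairs at 15 min: stopped, and by what, or still going (for what has run out or reacted, a solid counts together with what of it has only dissolved) (it is still moving / forward and back rates have come level / no working catalyst is left / all of the solid substrate has reacted / the coupling partner has run out first)
- part of the solid substrate that has turned into other species by 15 min (what has only dissolved does not count)
- amount of product at 15 min, in percent of the solid substrate charged
- amount of starting material at 15 min, in percent of the solid substrate charged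

Build the flask in steps. First take the main step: freeze the coupling partner at its charge and treat the cycle as pseudo-first-order in [starting material]. Divide the ochre product gain per minute over the later stretch by that level to get 0.588 min⁻¹. Scale this by catalyst charge to 0.392 min⁻¹; that scaling is a guess. With [starting material] frozen at the ochre level, this reckoning puts this flask at 77.0 % product by 15 min.

Next add dissolving. Draw a straight line through the two ochre stretches: as read, dissolving falls with [starting material] at 0.302 min⁻¹ and extrapolates to 0.128 min⁻¹ in empty solution. Set supply equal to consumption. My carried quantity is the balance level, the [starting material] at which dissolving replaces what the cycle takes, a steady state: 18.5 %. By this reckoning the level of this flask is higher than the ochre one, and product is made at 0.0723 min⁻¹ after a lag of 1.44 min. Carried to 15 min, that line asks for 98.0 % product plus the balance level, more than the charge.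

Last, let the solid end. By my reckoning the solid in this flask is gone at 12.7 min, and [starting material] then decays at 0.392 min⁻¹ to 7.54 % by 15 min, which gives 92.5 % as product and conversion, still moving.

The forecast shares my state of affairs, it is still moving, but differs from my reckoning in its numbers: conversion 64.5 %, product 64 %, starting material 15 %, holding that “the cycle looks catalyst-limited and near zero order”.

The flask gives: it is still moving, conversion 90.7 %, product 90.7 %, starting material 9.25 %.

    solid substrate ⇌ starting material, rate k1*(cs1 - [starting material]) while solid is left; crystals form when [starting material] > cs1 (solubility = 0.170 M, k = 0.00680 s⁻¹)
    catalyst intermediate C → free catalyst + product (k = 79.0 s⁻¹)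
    coupling partner + free catalyst ⇌ catalyst intermediate A (K = 1.70 L mol⁻¹, k = 13.0 L mol⁻¹ s⁻¹)
    catalyst intermediate B → by-product + catalyst intermediate C (k = 18.0 s⁻¹)
    starting material + catalyst intermediate A ⇌ catalyst intermediate B (K = 2.60 L mol⁻¹, k = 43.0 L mol⁻¹ s⁻¹)
    crystals ⇌ product, rate k6*(cs6 - [product]) while solid is left; crystals form when [product] > cs6 (solubility = 0.420 M, k = 0.0810 s⁻¹)

At 7.50 min this flask holds [starting material] at 17.1 %, beside the balance level of 18.5 %, and at 15.0 min solid substrate stands at 0 %, where the forecast kept about 20%. Now read the same flask at 4.0 min: the balance level puts [starting material] near 18.5 %, and rate and lag put product at 18.5 %. That neighbouring flask holds 16.2 % starting material and 20.0 % product.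

The numbers in the tables are calculated with constants of no real substance; noise was put on by code.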